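Ring C is cut at O1–C2 and C4–C4a (flavan numbering). This divides the target into a diarylmethane phenol (rings A and D) and an acyclic 2-benzyloxycinnamaldehyde (ring B with C2–C4). The key step exploits the C8a hydroxyl as the only free phenol of ring A, flanked by C8 (blocked by the CH2 bridge) and the free C4a. Condensation at C4a gives a vinylogous ortho-quinone methide, whose oxa-6π electrocyclisation joins both halves and closes ring C in one operation. C3 emerges as a masked ketone, so C2 is labile. One transfer hydrogenation with dynamic kinetic resolution then sets the cis C2/C3 pair.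

Key step: step 8

Naming: "ring D benzyl" stands for the group 2,6-dihydroxy-4-methoxy-5-methyl-3-[(2S)-2-methylbutanoyl]benzyl.

Assumption: in step 9 the C2 flank of the ketone (O1 and the aryl group) is taken to play the part of the aryl group in the usual model for RuCl(TsDPEN)(arene) catalysts, so the (R,R) catalyst should give the (3R) alcohol; should the sense be the reverse, the (S,S) catalyst is used.

Step 1
Reactants: 1 2-methylbenzene-1,3,5-triol (2-methylphloroglucinol); 2 (S)-2-methylbutanoyl chloride
Product: 3 (S)-2-methyl-1-(2,4,6-trihydroxy-3-methylphenyl)butan-1-one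
Conditions: AlCl3 (3.5 equiv), CH2Cl2/MeNO2, 0 °C to rt; then cold 1 M HCl
Reagents that add atoms: none
Why: Friedel–Crafts acylation of a very electron-rich arene whose two free ring carbons are equivalent, so one ketone should form, the acyl group shuts off a second acylation, and the (S) centre is carried in from 2 unchanged because no base is present and the temperature stays low.

Step 2
Reactants: 3 (S)-2-methyl-1-(2,4,6-trihydroxy-3-methylphenyl)butan-1-one
Product: 4 (S)-1-[4,6-bis(benzyloxy)-2-hydroxy-3-methylphenyl]-2-methylbutan-1-one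
Conditions: BnBr (2.05 equiv), K2CO3 (2.2 equiv), acetone, reflux
Reagents that add atoms: benzyl bromide, BrCc1ccccc1
Why: Williamson ether synthesis with two equivalents of halide, in which the hydroxyl para to the acyl group (most acidic) and the less hindered ortho hydroxyl should react, while the hydroxyl wedged between acyl and methyl stays locked in the hydrogen bond to the ketone.

Step 3
Reactants: 4 (S)-1-[4,6-bis(benzyloxy)-2-hydroxy-3-methylphenyl]-2-methylbutan-1-one
Product: 5 (S)-1-[4,6-bis(benzyloxy)-2-methoxy-3-methylphenyl]-2-methylbutan-1-one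
Conditions: MeI (3 equiv), K2CO3 (2 equiv), DMF, 50 °C
Reagents that add atoms: iodomethane, CI
Why: Williamson O-methylation of the single remaining phenol, which a small electrophile in a dipolar solvent should reach despite chelation, with a base too weak to enolise the hindered ketone.

Step 4
Reactants: 5 (S)-1-[4,6-bis(benzyloxy)-2-methoxy-3-methylphenyl]-2-methylbutan-1-one
Product: 6 (S)-1-(4,6-dihydroxy-2-methoxy-3-methylphenyl)-2-methylbutan-1-one
Conditions: H2 (1 atm), Pd/C, EtOAc/MeOH, rt
Reagents that add atoms: none
Why: Catalytic hydrogenolysis of two benzyl aryl ethers under neutral conditions, which should leave the methyl ether, the hindered aryl ketone and its α-centre untouched and frees the nucleophilic ring carbon between the two hydroxyls.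

Step 5
Reactants: 7 3,4-bis(benzyloxy)benzaldehyde; 8 (benzyloxy)acetaldehyde
Product: 9 (Z)-2-(benzyloxy)-3-[3,4-bis(benzyloxy)phenyl]prop-2-enal
Conditions: KOH (cat.), MeOH, 0 °C to rt, slow addition of 8 to excess 7
Reagents that add atoms: none
Why: Crossed aldol (Claisen–Schmidt) condensation in which only 8 can enolise and is kept dilute, and dehydration should give the conjugated enal with the aryl group trans to the formyl group.

Step 6
Reactants: 10 3,5-bis(benzyloxy)phenol
Product: 11 3,5-bis(benzyloxy)-2-[(dimethylamino)methyl]phenol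
Conditions: 37% aq. CH2O (1.0 equiv), 40% aq. Me2NH (1.0 equiv), EtOH, 0 °C to rt
Reagents that add atoms: formaldehyde, C=O; dimethylamine, CNC
Why: Mannich reaction of a phenol, steered to an ortho carbon by hydrogen bonding of the phenol to the aminomethylating species and by the crowding of the para carbon between two benzyloxy groups, with one equivalent of reagent to hold it at the mono stage.

Step 7
Reactants: 11 3,5-bis(benzyloxy)-2-[(dimethylamino)methyl]phenol; 6 (S)-1-(4,6-dihydroxy-2-methoxy-3-methylphenyl)-2-methylbutan-1-one
Product: 13 3,5-bis(benzyloxy)-2-(ring D benzyl)phenol, via ortho-quinone methide 12 (not isolated)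
Conditions: 6 (1.5 equiv), PhMe, 110 °C, N2 stream
Reagents that add atoms: none
Why: The acidic acylphloroglucinol 6 protonates the amine of 11, thermal elimination gives the donor-stabilised ortho-quinone methide 12, and the phenolate of 6 adds through its only free ring carbon in a Michael-type C-alkylation that restores the aromaticity of ring A.

Step 8
Reactants: 13 3,5-bis(benzyloxy)-2-(ring D benzyl)phenol; 9 (Z)-2-(benzyloxy)-3-[3,4-bis(benzyloxy)phenyl]prop-2-enal
Product: 16 5,7,3',4'-tetra-O-benzyl-8-(ring D benzyl)flavan-3-one as both C2 epimers, via vinylogous ortho-quinone methide 14 (not isolated), via 3-benzyloxy-2H-chromene 15 (not isolated)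
Conditions: ethylenediammonium diacetate (EDDA, 20 mol %), PhMe, 110 °C, Dean–Stark; then THF, 1 M aq. HCl, rt
Reagents that add atoms: water, O
Why: The amine salt turns enal 9 into its iminium ion, ring A of 13 attacks the former aldehyde carbon with C4a (the only free carbon ortho to the free phenol, because C8 already bears the CH2 bridge to ring D), and loss of the amine gives the vinylogous ortho-quinone methide 14. Compound 14 closes ring C by a thermal disrotatory oxa-6π electrocyclisation that forms O1–C2 and restores the aromaticity of ring A; the closest known reaction type is the formal (3+3) chromene synthesis from phenols and α,β-unsaturated aldehydes (Knoevenagel-type condensation, then electrocyclisation). The step needs ortho over para attack and 1,2- over 1,4-addition: attack at C6 is reversible and leads to no ring, so only the C4a adduct is drained by the cyclisation, and the donor aryl group and the 2-benzyloxy group lower the electrophilicity of the β-carbon of 9. The two phenols of ring D have no free ortho carbon and can only add reversibly. C2 is the only new stereocenter and is not controlled, which is intended, because aqueous acid then cleaves the enol ether of 15 to the C3 ketone, next to which C2 is configurationally labile. The benzyl aryl ethers, the CH2 bridge and the hindered, hydrogen-bonded ketone of ring D should survive both stages.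

Step 9
Reactants: 16 5,7,3',4'-tetra-O-benzyl-8-(ring D benzyl)flavan-3-one
Product: 17 (2R,3R)-5,7,3',4'-tetra-O-benzyl-8-(ring D benzyl)flavan-3-ol
Conditions: RuCl[(R,R)-TsDPEN](p-cymene) (2 mol %), HCO2H/Et3N (1:1), EtOAc, 40 °C, Ar
Reagents that add atoms: none
Why: Asymmetric transfer hydrogenation with dynamic kinetic resolution, as known for cyclic ketones with a labile α-aryl centre: C2–H lies between ketone, O1 and aryl and should be exchanged by Et3N faster than hydride is transferred, the chiral ruthenium hydride selects the (2R) ketone and attacks C3 from the face away from the C2 aryl group, which sets the (2R,3R) cis pair, while the hindered ring D ketone is not reduced.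

Step 10
Reactants: 17 (2R,3R)-5,7,3',4'-tetra-O-benzyl-8-(ring D benzyl)flavan-3-ol
Product: 18 target, (2R,3R)-8-(ring D benzyl)flavan-3,5,7,3',4'-pentaol
Conditions: H2 (1 atm), Pd(OH)2/C, THF/MeOH, rt
Reagents that add atoms: none
Why: Neutral catalytic hydrogenolysis of four benzyl aryl ethers, a standard last step for benzylated flavan-3-ols, which should spare the cyclic O1–C2 bond, the CH2 bridge, the ketone and all three stereocenters.

Compound list
1 | 2-methylbenzene-1,3,5-triol | Cc1c(O)cc(O)cc1O | starting material
2 | (S)-2-methylbutanoyl chloride | CC[C@H](C)C(=O)Cl | starting material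
3 | (S)-2-methyl-1-(2,4,6-trihydroxy-3-methylphenyl)butan-1-one | CC[C@H](C)C(=O)c1c(O)cc(O)c(C)c1O | intermediate
4 | (S)-1-[4,6-bis(benzyloxy)-2-hydroxy-3-methylphenyl]-2-methylbutan-1-one | CC[C@H](C)C(=O)c1c(OCc2ccccc2)cc(OCc2ccccc2)c(C)c1O | intermediate
5 | (S)-1-[4,6-bis(benzyloxy)-2-methoxy-3-methylphenyl]-2-methylbutan-1-one | CC[C@H](C)C(=O)c1c(OCc2ccccc2)cc(OCc2ccccc2)c(C)c1OC | intermediate
6 | (S)-1-(4,6-dihydroxy-2-methoxy-3-methylphenyl)-2-methylbutan-1-one | CC[C@H](C)C(=O)c1c(O)cc(O)c(C)c1OC | intermediate
7 | 3,4-bis(benzyloxy)benzaldehyde | O=Cc1ccc(OCc2ccccc2)c(OCc2ccccc2)c1 | starting material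
8 | (benzyloxy)acetaldehyde | O=CCOCc1ccccc1 | starting material
9 | (Z)-2-(benzyloxy)-3-[3,4-bis(benzyloxy)phenyl]prop-2-enal | O=C/C(OCc1ccccc1)=C/c1ccc(OCc2ccccc2)c(OCc2ccccc2)c1 | intermediate
10 | 3,5-bis(benzyloxy)phenol | Oc1cc(OCc2ccccc2)cc(OCc2ccccc2)c1 | starting material
11 | 3,5-bis(benzyloxy)-2-[(dimethylamino)methyl]phenol | CN(C)Cc1c(O)cc(OCc2ccccc2)cc1OCc1ccccc1 | intermediate
12 | 3,5-bis(benzyloxy)-6-methylidenecyclohexa-2,4-dien-1-one (ortho-quinone methide, not isolated) | C=C1C(=O)C=C(OCc2ccccc2)C=C1OCc1ccccc1 | intermediate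
13 | 3,5-bis(benzyloxy)-2-(ring D benzyl)phenol | CC[C@H](C)C(=O)c1c(O)c(Cc2c(O)cc(OCc3ccccc3)cc2OCc2ccccc2)c(O)c(C)c1OC | intermediate
14 | vinylogous ortho-quinone methide from 13 and 9 (not isolated) | CC[C@H](C)C(=O)c1c(O)c(CC2=C(OCc3ccccc3)C=C(OCc3ccccc3)C(=CC(OCc3ccccc3)=Cc3ccc(OCc4ccccc4)c(OCc4ccccc4)c3)C2=O)c(O)c(C)c1OC | intermediate
15 | 3,5,7-tris(benzyloxy)-2-[3,4-bis(benzyloxy)phenyl]-8-(ring D benzyl)-2H-chromene, both C2 configurations (not isolated) | CC[C@H](C)C(=O)c1c(O)c(Cc2c(OCc3ccccc3)cc(OCc3ccccc3)c3c2OC(c2ccc(OCc4ccccc4)c(OCc4ccccc4)c2)C(OCc2ccccc2)=C3)c(O)c(C)c1OC | intermediate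
16 | 5,7,3',4'-tetra-O-benzyl-8-(ring D benzyl)flavan-3-one, both C2 configurations | CC[C@H](C)C(=O)c1c(O)c(Cc2c(OCc3ccccc3)cc(OCc3ccccc3)c3c2OC(c2ccc(OCc4ccccc4)c(OCc4ccccc4)c2)C(=O)C3)c(O)c(C)c1OC | intermediate
17 | (2R,3R)-5,7,3',4'-tetra-O-benzyl-8-(ring D benzyl)flavan-3-ol | CC[C@H](C)C(=O)c1c(O)c(Cc2c(OCc3ccccc3)cc(OCc3ccccc3)c3c2O[C@H](c2ccc(OCc4ccccc4)c(OCc4ccccc4)c2)[C@H](O)C3)c(O)c(C)c1OC | intermediate
18 | (2R,3R)-8-(ring D benzyl)flavan-3,5,7,3',4'-pentaol (CNP0299940.3) | CC[C@H](C)C(=O)c1c(O)c(Cc2c(O)cc(O)c3c2O[C@H](c2ccc(O)c(O)c2)[C@H](O)C3)c(O)c(C)c1OC | target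

Total step count: 10
Longest linear sequence: 8 steps (steps 1–4, then 7–10)

Steps most likely to fail

Step 8. The condensation of the donor-substituted, α-branched enal may be sluggish. Conjugate addition may compete with attack at the formyl carbon, and prolonged heating may start exchange of the CH2 bridge. The fallback sets out from 13 and comes back at 16, and closes ring C by a polar domino sequence instead of a pericyclic one. Ortho-formylation of 13 with MgCl2, Et3N and paraformaldehyde (Casnati–Skattebøl formylation, possible only at C4a) gives the salicylaldehyde F1. DABCO-mediated oxa-Michael/Henry/dehydration with commercial (E)-3,4-bis(benzyloxy)-β-nitrostyrene then forms O1–C2 and C3–C4 and gives the 3-nitro-2H-chromene F2. Reduction of the nitroalkene with Fe in aqueous AcOH at 80 °C, with hydrolysis of the resulting imine, gives 16.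

Step 9. Epimerisation at C2 may be too slow relative to hydride transfer. The catalyst may also discriminate poorly between the two flanks of a ketone that is not conjugated to an arene. The fallback sets out from 16 and comes back at 17, and replaces catalyst control by substrate control plus separation and recycling. LiBH(s-Bu)3 in THF at −78 °C should deliver hydride anti to the C2 aryl group and give only cis alcohols, that is 17 together with its (2S,3S) diastereomer F3. The two are separated by preparative chromatography on a chiral stationary phase. F3 is returned to 16 by Parikh–Doering oxidation, equilibrated at C2 with Et3N and reduced again.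

Step 7. The quinone methide may condense with itself, ring A may be alkylated twice, and the bridge may exchange at 110 °C. The fallback sets out from 10 and comes back at 13, and forms the bridge through a cation at low temperature. Ortho-formylation of 10 with MgCl2, Et3N and paraformaldehyde gives 2-hydroxy-4,6-bis(benzyloxy)benzaldehyde F4. A reductive Friedel–Crafts benzylation of 6 with F4 (Et3SiH, CF3CO2H, CH2Cl2, 0 °C) then gives 13. Attack of 6 on the protonated aldehyde before or after the first hydride transfer leads to the same product.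

Further compounds
F1 | step 8 | 4,6-bis(benzyloxy)-2-hydroxy-3-(ring D benzyl)benzaldehyde | CC[C@H](C)C(=O)c1c(O)c(Cc2c(O)c(C=O)c(OCc3ccccc3)cc2OCc2ccccc2)c(O)c(C)c1OC
F2 | step 8 | 5,7-bis(benzyloxy)-2-[3,4-bis(benzyloxy)phenyl]-3-nitro-8-(ring D benzyl)-2H-chromene, both C2 configurations | CC[C@H](C)C(=O)c1c(O)c(Cc2c(OCc3ccccc3)cc(OCc3ccccc3)c3c2OC(c2ccc(OCc4ccccc4)c(OCc4ccccc4)c2)C([N+](=O)[O-])=C3)c(O)c(C)c1OC
F3 | step 9 | (2S,3S)-5,7,3',4'-tetra-O-benzyl-8-(ring D benzyl)flavan-3-ol | CC[C@H](C)C(=O)c1c(O)c(Cc2c(OCc3ccccc3)cc(OCc3ccccc3)c3c2O[C@@H](c2ccc(OCc4ccccc4)c(OCc4ccccc4)c2)[C@@H](O)C3)c(O)c(C)c1OC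
F4 | step 7 | 2-hydroxy-4,6-bis(benzyloxy)benzaldehyde | O=Cc1c(O)cc(OCc2ccccc2)cc1OCc1ccccc1
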